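**Leftover gap.** Once starting material reads zero, target stands short of the charge and stays there: by 2.60% on the beta plateau and by 5.25% on the zeta plateau.

| flask | starting material | temperature | remark | time |
|---|---|---|---|---|
| beta | 0.75 M | 48 °C | run made earlier |  |
| zeta | 1.1 M | 64 °C | run made earlier |  |
| Friday's | 1.5 M | 40 °C |  | 20 min |
| Saturday's | 1.5 M | 70 °C |  | 20 min |
| Monday's | 1.5 M | 55 °C |  | 20 min |

| run | time / min | target / % | starting material / % |
|---|---|---|---|
| beta | 1.50 | 43 | 54 |
| beta | 3.00 | 81 | 11 |
| beta | 5.00 | 97 | 0 |
| beta | 6.00 | 98 | 0 |
| beta | 8.00 | 98 | 0 |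
| beta | 10.0 | 96 | 0 |
| beta | 12.0 | 98 | 1 |
| zeta | 0.200 | 14 | 81 |
| zeta | 0.667 | 47 | 44 |
| zeta | 1.00 | 77 | 20 |
| zeta | 1.50 | 95 | 0 |
| zeta | 2.50 | 96 | 0 |
| zeta | 3.00 | 93 | 0 |
| zeta | 4.00 | 95 | 2 |

(scatter of a reading: 1.5 percentage points)

- which flask leads in amount of target, in percent of the starting material charged ("all alike" within 1.5 percentage points) (Friday's / Saturday's / Monday's / all alike)
- how much target is there at the end, in percent of the starting material charged: Friday's
- how much target is there at the end, in percent of the starting material charged: Saturday's
- how much target is there at the end, in percent of the starting material charged: Monday's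



**Bench rule.** Starting material falls in a straight line, a zero-order main step: 0.215 M min⁻¹ in beta, 0.839 M min⁻¹ in zeta. Friday's lies half that temperature step below beta, so on a logarithmic scale Friday's flask is reckoned to empty in about 13.8 min, less than its 20 min.

Suppose a side step goes with the square of c(starting material) beside that flat main step. Averaged over the fall, the square is a third of its starting value, so the gap equals the square of the ratio of the charge to c_L. Here c_L is the loss charge, read as 4.65 M from beta and 4.80 M from zeta, at different temperatures, and carried as 4.73 M. At 1.5 M this reckoning gives 89.9% target in each flask.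

**Its border.** The rule needs a small side-to-main ratio at the start, which is three times the gap: 0.0756 in beta but 0.302 at 1.5 M. There the rule overstates the gap, so this reckoning expects target a little above that figure, and the flasks alike.

**The forecast.** It differs: 96.5%, 92% and 95% for Friday's, Saturday's and Monday's, with Friday's leading, on the ground “the loss grows with temperature and/or concentration”.

**The flasks.** Friday's gives 91.7%, Saturday's 91.9%, Monday's 91.8%: all alike.

    starting material → target, rate k1*[starting material]/(1 + ([starting material]/sat1)) (7.71 mM, k = 2.94 s⁻¹, Ea = 77.0 kJ mol⁻¹)
    2 starting material → homo dimer (k = 0.00141 L mol⁻¹ s⁻¹, Ea = 76.0 kJ mol⁻¹)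
    (constants at 70 °C)

**Where they part.** From 40 °C to 70 °C the target step and the homo dimer step speed up by like factors, 13 and 13. At Monday's start the target step uses starting material at 3.5 times the homo dimer step's rate, a selectivity factor for that moment. For a neighbour of Monday's flask, charged at 0.90 M with all else held, c_L gives 96.4% target. That flask gives 96.7%, with homo dimer at 3.26%.

All runs are simulated for an exercise.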